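**Plan**

- Numbering used below: furanone ring O1, C2 (C=O), C3, C4, C5; C6 is the exocyclic CH; C7 is the carbinol carbon.
- Retrosynthesis: C7–OH is traced back to the C7 ketone; then C3–C7 and C4–C5 are cut together (with removal of the C5=C6 unsaturation) to give aldehyde 7 as an aroyl radical source and enol ester 6; O1–C5 of 6 is cut to acid 5 and alkyne 3; C2–C3 is cut to alkyne 3 and CO2; both bromophenol units come from aldehyde 1.
- Forward order: aryl–C4≡C3 alkyne, then C2 (carboxylation), then O1–C5=C6–aryl (enol ester). The only ring, the furanone, is closed last at C4–C5 in step 5, which also joins C7 to C3 and creates the C5=C6 alkene.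
- Enabling feature: C4 is the aryl-bearing carbon of a former arylpropiolate alkyne (C3≡C4). A radical adding at C3 leaves an aryl-stabilised vinyl radical at C4, five atoms (C4–C3–C2–O1–C5) from an enol-ester carbon C5 whose neighbour C6 is benzylic. The C3 substituent at the ketone level is an aroyl group, so an aroyl radical can start the cascade.
- Stereochemistry: the Z geometry of C5=C6 is thermodynamic (step 5); the single stereocentre C7 (S) comes from a Corey–Bakshi–Shibata reduction of the aroyl ketone (step 6). The two phenols are carried as triisopropylsilyl ethers.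

Key step: step 5

Assumptions: aldehydes 1 and 7 are taken as commercial. The alkene geometry of enol ester 6 is lost in step 5 (C6 becomes a freely rotating radical and cation), so 6 is drawn as the Z isomer expected from step 4 without this being a requirement.

**Step 1**
Reactants: 1 3-bromo-4-hydroxybenzaldehyde
Product: 2 3-bromo-4-(triisopropylsilyloxy)benzaldehyde
Conditions: iPr3SiCl, imidazole, DMF, rt
Reagents that add atoms: chlorotriisopropylsilane, CC(C)[Si](Cl)(C(C)C)C(C)C
Why: O-silylation of the acidic ortho-bromophenol (silyl ether formation) should be fast and leave the aldehyde untouched; the bulky silyl ether is chosen to survive the Grignard, radical and borane steps and to leave under buffered fluoride at the end.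

**Step 2**
Reactants: 2 3-bromo-4-(triisopropylsilyloxy)benzaldehyde
Product: 3 (2-bromo-4-ethynylphenoxy)triisopropylsilane
Conditions: Me3SiCHN2, LiN(iPr)2, THF, −78 °C to rt
Reagents that add atoms: (trimethylsilyl)diazomethane, C[Si](C)(C)C=[N+]=[N-]
Why: Colvin rearrangement: lithiated trimethylsilyldiazomethane adds to the aldehyde, Peterson-type loss of silanolate and then of N2 gives an alkylidene carbene, and its 1,2-hydrogen shift should give the terminal alkyne under aprotic conditions that spare the aryl silyl ether and the aryl bromide.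

**Step 3**
Reactants: 3 (2-bromo-4-ethynylphenoxy)triisopropylsilane
Product: 5 3-[3-bromo-4-(triisopropylsilyloxy)phenyl]prop-2-ynoic acid, via alkynylmagnesium bromide 4 (not isolated)
Conditions: EtMgBr, THF, 0 to 40 °C; CO2 (1 atm), 0 °C to rt; then 1 M HCl
Reagents that add atoms: carbon dioxide, O=C=O
Why: Deprotonation of the terminal alkyne by the Grignard reagent and carboxylation of the alkynylmagnesium species (Grignard carboxylation) should give the arylpropiolic acid, since EtMgBr does not exchange with the aryl bromide under these conditions.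

**Step 4**
Reactants: 5 3-[3-bromo-4-(triisopropylsilyloxy)phenyl]prop-2-ynoic acid; 3 (2-bromo-4-ethynylphenoxy)triisopropylsilane
Product: 6 (Z)-2-[3-bromo-4-(triisopropylsilyloxy)phenyl]ethenyl 3-[3-bromo-4-(triisopropylsilyloxy)phenyl]prop-2-ynoate
Conditions: [RuCl2(p-cymene)]2 (1 mol%), P(4-ClC6H4)3 (3 mol%), 4-(dimethylamino)pyridine (4 mol%), toluene, 60 °C
Reagents that add atoms: none
Why: Ruthenium-catalysed anti-Markovnikov addition of a carboxylic acid to a terminal alkyne (through a ruthenium vinylidene) should give the Z enol ester; the internal alkyne of 5 cannot form a vinylidene and should stay intact.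

**Step 5**
Reactants: 6 (Z)-2-[3-bromo-4-(triisopropylsilyloxy)phenyl]ethenyl 3-[3-bromo-4-(triisopropylsilyloxy)phenyl]prop-2-ynoate; 7 3,5-dibromo-4-methoxybenzaldehyde
Product: 8 (5Z)-4-[3-bromo-4-(triisopropylsilyloxy)phenyl]-5-{[3-bromo-4-(triisopropylsilyloxy)phenyl]methylidene}-3-(3,5-dibromo-4-methoxybenzoyl)furan-2(5H)-one
Conditions: 7 (2.5 equiv), K2S2O8 (2.5 equiv), nBu4NHSO4 (20 mol%), ClCH2CH2Cl, 90 °C
Reagents that add atoms: none
Why: Proposed new method: sulfate radical anion from K2S2O8 abstracts the formyl hydrogen of 7, the nucleophilic aroyl radical adds to C3 of the electron-poor arylpropiolate to give the aryl-stabilised vinyl radical at C4, this radical attacks the enol-ester carbon C5, and the benzylic C6 radical is oxidised by persulfate to a cation that loses the C5 proton to form the exocyclic alkene. The closest known reaction type is the oxidative radical acylation–cyclization of aryl alkynoates with aldehydes or 2-oxo acids, where the same vinyl radical attacks the oxygen-bearing ipso carbon of the ester aryl group (3-acyl spirolactones and 3-acylcoumarins); here that ipso carbon is replaced by the more reactive alkene carbon C5. The furanone is the only ring formed and is closed in the 5-exo-trig mode through the s-cis ester conformer. No stereocentre is created, and the C5=C6 geometry should be Z under thermodynamic control, because the E isomer would force the C6 aryl group against the C4 aryl group. The step needs the aroyl radical to choose the alkynoate over the styrenic enol-ester alkene and the vinyl radical to choose 5-exo over 6-endo closure; polarity matching with the acceptor alkyne and the electron-rich 1,2-disubstituted nature of the enol ester should secure the first, and formation of a benzylic radical on 5-exo attack the second.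

**Step 6**
Reactants: 8 (5Z)-4-[3-bromo-4-(triisopropylsilyloxy)phenyl]-5-{[3-bromo-4-(triisopropylsilyloxy)phenyl]methylidene}-3-(3,5-dibromo-4-methoxybenzoyl)furan-2(5H)-one
Product: 9 (5Z)-4-[3-bromo-4-(triisopropylsilyloxy)phenyl]-5-{[3-bromo-4-(triisopropylsilyloxy)phenyl]methylidene}-3-[(S)-(3,5-dibromo-4-methoxyphenyl)(hydroxy)methyl]furan-2(5H)-one
Conditions: the appropriate enantiomer of Me-CBS oxazaborolidine [1-methyl-3,3-diphenyltetrahydro-1H,3H-pyrrolo[1,2-c][1,3,2]oxazaborole] (20 mol%), catecholborane (2 equiv), toluene/CH2Cl2, −78 to −20 °C; then MeOH, aq. NaHCO3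
Reagents that add atoms: none
Why: Corey–Bakshi–Shibata reduction: the oxazaborolidine boron should bind the ketone oxygen syn to the flat, ortho-unsubstituted aryl group (small) and anti to the twisted, fully substituted furanone carbon C3 (large), so that, by choice of the catalyst enantiomer, hydride is delivered to the Re face of C7 and sets the S carbinol, with 1,2-selectivity over conjugate reduction of the dienyl lactone.

**Step 7**
Reactants: 9 (5Z)-4-[3-bromo-4-(triisopropylsilyloxy)phenyl]-5-{[3-bromo-4-(triisopropylsilyloxy)phenyl]methylidene}-3-[(S)-(3,5-dibromo-4-methoxyphenyl)(hydroxy)methyl]furan-2(5H)-one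
Product: 10 (5Z)-4-(3-bromo-4-hydroxyphenyl)-5-[(3-bromo-4-hydroxyphenyl)methylidene]-3-[(S)-(3,5-dibromo-4-methoxyphenyl)(hydroxy)methyl]furan-2(5H)-one
Conditions: nBu4NF, AcOH (1:1, 2.5 equiv), THF, 0 °C
Reagents that add atoms: none
Why: Fluoride-mediated cleavage of the two aryl silyl ethers (desilylation), buffered with acetic acid so that neither the lactone nor the allylic benzylic carbinol meets strong base or an ionising acid, should release the target without touching the stereocentre.

**Compound list**

1 | 3-bromo-4-hydroxybenzaldehyde | O=Cc1ccc(O)c(Br)c1 | starting material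
2 | 3-bromo-4-(triisopropylsilyloxy)benzaldehyde | O=Cc1ccc(O[Si](C(C)C)(C(C)C)C(C)C)c(Br)c1 | intermediate
3 | (2-bromo-4-ethynylphenoxy)triisopropylsilane | C#Cc1ccc(O[Si](C(C)C)(C(C)C)C(C)C)c(Br)c1 | intermediate
4 | {[3-bromo-4-(triisopropylsilyloxy)phenyl]ethynyl}magnesium bromide (not isolated) | Br[Mg]C#Cc1ccc(O[Si](C(C)C)(C(C)C)C(C)C)c(Br)c1 | intermediate
5 | 3-[3-bromo-4-(triisopropylsilyloxy)phenyl]prop-2-ynoic acid | OC(=O)C#Cc1ccc(O[Si](C(C)C)(C(C)C)C(C)C)c(Br)c1 | intermediate
6 | (Z)-2-[3-bromo-4-(triisopropylsilyloxy)phenyl]ethenyl 3-[3-bromo-4-(triisopropylsilyloxy)phenyl]prop-2-ynoate | O=C(C#Cc1ccc(O[Si](C(C)C)(C(C)C)C(C)C)c(Br)c1)O/C=C\c1ccc(O[Si](C(C)C)(C(C)C)C(C)C)c(Br)c1 | intermediate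
7 | 3,5-dibromo-4-methoxybenzaldehyde | COc1c(Br)cc(C=O)cc1Br | starting material
8 | (5Z)-4-[3-bromo-4-(triisopropylsilyloxy)phenyl]-5-{[3-bromo-4-(triisopropylsilyloxy)phenyl]methylidene}-3-(3,5-dibromo-4-methoxybenzoyl)furan-2(5H)-one | COc1c(Br)cc(C(=O)C2=C(c3ccc(O[Si](C(C)C)(C(C)C)C(C)C)c(Br)c3)/C(=C/c3ccc(O[Si](C(C)C)(C(C)C)C(C)C)c(Br)c3)OC2=O)cc1Br | intermediate
9 | (5Z)-4-[3-bromo-4-(triisopropylsilyloxy)phenyl]-5-{[3-bromo-4-(triisopropylsilyloxy)phenyl]methylidene}-3-[(S)-(3,5-dibromo-4-methoxyphenyl)(hydroxy)methyl]furan-2(5H)-one | COc1c(Br)cc([C@H](O)C2=C(c3ccc(O[Si](C(C)C)(C(C)C)C(C)C)c(Br)c3)/C(=C/c3ccc(O[Si](C(C)C)(C(C)C)C(C)C)c(Br)c3)OC2=O)cc1Br | intermediate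
10 | (5Z)-4-(3-bromo-4-hydroxyphenyl)-5-[(3-bromo-4-hydroxyphenyl)methylidene]-3-[(S)-(3,5-dibromo-4-methoxyphenyl)(hydroxy)methyl]furan-2(5H)-one (CID71459453) | COc1c(Br)cc([C@H](O)C2=C(c3ccc(O)c(Br)c3)/C(=C/c3ccc(O)c(Br)c3)OC2=O)cc1Br | target

**Step count and risks**

Total steps: 7. Longest linear sequence: 7 steps (1 to 10; alkyne 3 is used twice, in steps 3 and 4).

Steps most likely to fail:

1. Step 5 (Proposed new method). The aroyl radical may add to the styrenic enol-ester alkene instead of the alkynoate, the vinyl radical may close 6-endo to a pyranone, or the enol ester may be cleaved oxidatively before cyclization. The fallback uses known chemistry, sets out from alkynylmagnesium bromide 4 (made from 3 as in step 3) and aldehyde 7, and returns at 8. Addition of 4 to 7 (THF, 0 °C) should give racemic 1-(3,5-dibromo-4-methoxyphenyl)-3-[3-bromo-4-(triisopropylsilyloxy)phenyl]prop-2-yn-1-ol F1, and MnO2 (CH2Cl2, rt) should give the ynone F2. Heating F2 with 5-ethoxy-4-methyloxazole in toluene (80–110 °C) should give, by Diels–Alder addition across C2 and C5 of the oxazole, the bridged cycloadduct F3, which loses acetonitrile by cycloreversion to give the 2-ethoxyfuran F4 with the aroyl group next to the ethoxy-bearing carbon. Dilute HCl in THF should hydrolyse F4 to the 3-aroyl-4-arylfuran-2(5H)-one F5, and piperidine-mediated vinylogous Knoevenagel condensation of F5 with aldehyde 2 (toluene, rt) should give 8. In this variant C4–C5 is formed in the cycloaddition and the exocyclic alkene in a separate condensation.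

2. Step 6. Facial selectivity may be poor if the oxazaborolidine does not distinguish the aryl group from the furanone carbon, or hydride may be delivered in a conjugate (1,6) sense to C6. The fallback sets out from 8 and returns at 9. Luche reduction (NaBH4, CeCl3·7H2O, MeOH/THF, −40 °C) should give the racemic alcohol F6 by 1,2-addition; preparative chromatography on a chiral stationary phase should separate 9 from its R enantiomer F7, which MnO2 oxidation returns to 8 for another pass.

3. Step 4. The arylpropiolic acid may decarboxylate, or Markovnikov addition or catalyst deactivation by the alkynoic acid may compete. The fallback sets out from 3 and 5 and returns at 6. Hydroboration of 3 with dicyclohexylborane (THF, 0 °C) should give the E-alkenylborane F8, and oxidation with NaBO3·4H2O the arylacetaldehyde F9. (COCl)2 with catalytic DMF should convert 5 into the acid chloride F10. Deprotonation of F9 with KN(SiMe3)2 (THF, −78 °C) gives the potassium enolate F11, and O-acylation by F10 should give 6 together with its E isomer F12; both isomers are expected to converge on 8 in step 5.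

**Further compounds**

F1 | step 5 | 1-(3,5-dibromo-4-methoxyphenyl)-3-[3-bromo-4-(triisopropylsilyloxy)phenyl]prop-2-yn-1-ol (racemic) | COc1c(Br)cc(C(O)C#Cc2ccc(O[Si](C(C)C)(C(C)C)C(C)C)c(Br)c2)cc1Br
F2 | step 5 | 1-(3,5-dibromo-4-methoxyphenyl)-3-[3-bromo-4-(triisopropylsilyloxy)phenyl]prop-2-yn-1-one | COc1c(Br)cc(C(=O)C#Cc2ccc(O[Si](C(C)C)(C(C)C)C(C)C)c(Br)c2)cc1Br
F3 | step 5 | 7-oxa-2-azabicyclo[2.2.1]hepta-2,5-diene cycloadduct of F2 and 5-ethoxy-4-methyloxazole (not isolated) | CCOC12OC(N=C1C)C(c1ccc(O[Si](C(C)C)(C(C)C)C(C)C)c(Br)c1)=C2C(=O)c1cc(Br)c(OC)c(Br)c1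
F4 | step 5 | {4-[3-bromo-4-(triisopropylsilyloxy)phenyl]-2-ethoxyfuran-3-yl}(3,5-dibromo-4-methoxyphenyl)methanone | CCOc1occ(-c2ccc(O[Si](C(C)C)(C(C)C)C(C)C)c(Br)c2)c1C(=O)c1cc(Br)c(OC)c(Br)c1
F5 | step 5 | 4-[3-bromo-4-(triisopropylsilyloxy)phenyl]-3-(3,5-dibromo-4-methoxybenzoyl)furan-2(5H)-one | COc1c(Br)cc(C(=O)C2=C(c3ccc(O[Si](C(C)C)(C(C)C)C(C)C)c(Br)c3)COC2=O)cc1Br
F6 | step 6 | racemic form of alcohol 9 | COc1c(Br)cc(C(O)C2=C(c3ccc(O[Si](C(C)C)(C(C)C)C(C)C)c(Br)c3)/C(=C/c3ccc(O[Si](C(C)C)(C(C)C)C(C)C)c(Br)c3)OC2=O)cc1Br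
F7 | step 6 | R enantiomer of alcohol 9 | COc1c(Br)cc([C@@H](O)C2=C(c3ccc(O[Si](C(C)C)(C(C)C)C(C)C)c(Br)c3)/C(=C/c3ccc(O[Si](C(C)C)(C(C)C)C(C)C)c(Br)c3)OC2=O)cc1Br
F8 | step 4 | (E)-{2-[3-bromo-4-(triisopropylsilyloxy)phenyl]ethenyl}dicyclohexylborane (not isolated) | C1CCCCC1B(/C=C/c2ccc(O[Si](C(C)C)(C(C)C)C(C)C)c(Br)c2)C1CCCCC1
F9 | step 4 | [3-bromo-4-(triisopropylsilyloxy)phenyl]acetaldehyde | O=CCc1ccc(O[Si](C(C)C)(C(C)C)C(C)C)c(Br)c1
F10 | step 4 | 3-[3-bromo-4-(triisopropylsilyloxy)phenyl]prop-2-ynoyl chloride | O=C(Cl)C#Cc1ccc(O[Si](C(C)C)(C(C)C)C(C)C)c(Br)c1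
F11 | step 4 | potassium 2-[3-bromo-4-(triisopropylsilyloxy)phenyl]ethenolate (not isolated) | [K+].[O-]C=Cc1ccc(O[Si](C(C)C)(C(C)C)C(C)C)c(Br)c1
F12 | step 4 | E isomer of enol ester 6 | O=C(C#Cc1ccc(O[Si](C(C)C)(C(C)C)C(C)C)c(Br)c1)O/C=C/c1ccc(O[Si](C(C)C)(C(C)C)C(C)C)c(Br)c1
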